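- How far has the electrophile gone at 2.0 d, and how much of the unused nucleophile is free then? I count in fractions of the electrophile charged.

| setting | north-east | west | flask |
|---|---|---|---|
| electrophile | 0.010 M | 0.020 M | 0.010 M |
| nucleophile | 0.0105 M | 0.0105 M | 0.0105 M |
| free base | 3 mM | 3 mM | 3.00 mM |
| protic impurity | 0.20 mM | 0.20 mM | 0.200 mM |
| remark | the very flask that is asked about, followed so far | run made earlier |  |
| time |  |  | 2.0 d |

| run | time / h | electrophile / % | target / % |
|---|---|---|---|
| north-east | 4.00 | 36.2 | 64.3 |
| north-east | 8.00 | 34.2 | 66.9 |
| north-east | 12.0 | 34.1 | 66.7 |
| north-east | 15.0 | 32.2 | 66.3 |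
| north-east | 20.0 | 33.8 | 67.8 |
| west | 1.50 | 67.2 | 31.4 |
| west | 5.00 | 63.9 | 35.7 |
| west | 8.00 | 63.9 | 37.8 |
| west | 15.0 | 62.7 | 35.5 |
| west | 20.0 | 62.4 | 36.2 |

(scatter of a reading: 1 percentage point)

1. part of the electrophile that has reacted at 2.0 d
2. share of the unused nucleophile that is free and not bound as protonated nucleophile, at 2.0 d

- the earlier runs do not show how much of nucleophile is bound; that part of a forecast is a guess

- First instants: in the north-east run, target reads 64.3% at 4.00 h, far earlier than 2.0 d, so the coupling of electrophile with nucleophile is fast. I suppose that each turnover sets free one acid, that free base, charged at 30.0%, ends up holding its own amount of that acid, and that protic impurity, at 2.00%, spends its own amount of the 105% of nucleophile.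
- Middle: I make no assumption about which of the two takes up acid first, free base or nucleophile. I only balance: acid that free base does not hold I count as parked on nucleophile, so in the balance each turnover beyond 30.0% costs two nucleophiles, one coupled and one parked as protonated nucleophile.
- End: I look for the turnover at which unused nucleophile (charge less impurity less turnover) equals the acid beyond the base (turnover less base). This gives 66.5%. I call it the acid stop: half of nucleophile less impurity plus base, over electrophile.
- Check: north-east target reads 66.9% at 8.00 h and 67.8% at 20.0 h, flat within the scatter of 1 percentage point and above the stop. The west run, with twice the electrophile, has a stop of 33.2% and reads 36.2% at 20.0 h.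
- My reckoning: I commit to the north-east plateau, a reading of 66.9%. The free share I can only guess.
- The forecast says 67.5% reacted and 8% free, adding “The free share is a guess”.
- The flask gives 67.7% reacted and 18.4% free.

    nucleophile + protic impurity → quenched reagent (k = 20.1 /M/min)
    acid set free + free base ⇌ salt of the base (K = 2.46 × 10⁷ /M, k = 6.86 /M/min)
    nucleophile + acid set free ⇌ protonated nucleophile, settled at all times (K = 4940 /M)
    electrophile + nucleophile ⇌ acid set free + target (K = 2.89, k = 5.07 /M/min)

- The coupling, taken by itself and both ways together, relaxes with a half-life of 0.349 h at the asked time, far shorter than the 2.0 d of this flask, and at 20.0 d the part reacted is still 67.7%: what stands in this flask is an equilibrium and not a stage on the way. The acid stop lies 1.2 points below the result of this flask, and for a neighbour flask charged with 12.0% of free base it reckons 57.5%, where that flask reaches 60.3%.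

The data were generated by integration from invented constants, noise included.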